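The benzene ring is built rather than bought: bonds C1–C2, C3–C4 and C1–C6 of the arene are made in one thermal operation from a 3-substituted cyclobutenone (supplying C1, C6, C5, C4) and ethoxyacetylene (supplying C2, C3). This exploits the 1,3,5-pattern of the ring, in which the oxygens on C1 and C3 are both meta to the single carbon substituent, the side-chain carbon C1′ on C5. The step delivers the fully substituted resorcinol core as its monoethyl ether. Its precursor is a cyclobutenone whose C3 carries a CH2 group bound to the C2′ ketone, masked as a dioxolane and bearing the henicosyl chain.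

Key step: step 7

Remark on the chemistry: the target is achiral, so no stereocentre has to be controlled. The carbinol centre made in step 2 and the ring sp3 centre of the transient alkenylcyclobutenone in step 7 are formed as racemates and are erased later.

Step 1
Reactants: 1 1-docosanol
Product: 2 docosanal
Conditions: IBX (1.5 equiv), EtOAc, 80 °C; filter
Reagents that add atoms: none
Why: IBX oxidation of a primary alcohol stops at the aldehyde, and hot ethyl acetate keeps the waxy C22 substrate in solution while the spent oxidant is removed by filtration.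

Step 2
Reactants: 2 docosanal; 3 propargyl bromide
Product: 5 pentacos-1-yn-4-ol (racemic), via allenylzinc bromide 4 (not isolated)
Conditions: Zn dust (activated), THF, 0 °C → rt; cold 1 M HCl work-up
Reagents that add atoms: none
Why: In this zinc Barbier propargylation the allenylzinc species adds to the aldehyde through a cyclic SE2′ transition state and should give the homopropargylic alcohol; the new carbinol centre forms as a racemate and is oxidised away in step 3.

Step 3
Reactants: 5 pentacos-1-yn-4-ol (racemic)
Product: 6 pentacos-1-yn-4-one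
Conditions: Dess–Martin periodinane (1.3 equiv), CH2Cl2, 0 °C → rt; dilute with hexane, filter through a short silica pad, use at once
Reagents that add atoms: none
Why: Dess–Martin oxidation runs under neutral to weakly acidic conditions, so the β,γ-alkynyl ketone should form without the base-induced shift to the allenyl ketone, provided the work-up avoids base.

Step 4
Reactants: 6 pentacos-1-yn-4-one
Product: 7 2-henicosyl-2-(prop-2-yn-1-yl)-1,3-dioxolane
Conditions: 1,2-bis(trimethylsilyloxy)ethane (2 equiv), TMSOTf (5 mol%), CH2Cl2, −78 → −20 °C; pyridine quench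
Reagents that add atoms: 1,2-bis(trimethylsilyloxy)ethane, C[Si](C)(C)OCCO[Si](C)(C)C
Why: Noyori ketalisation works at low temperature without free Brønsted acid, base or water, which is the standard way to ketalise a β,γ-unsaturated ketone without migration of the unsaturation.

Step 5
Reactants: 7 2-henicosyl-2-(prop-2-yn-1-yl)-1,3-dioxolane; 8 trichloroacetyl chloride
Product: 10 4,4-dichloro-3-[(2-henicosyl-1,3-dioxolan-2-yl)methyl]cyclobut-2-en-1-one, via dichloroketene 9 (not isolated)
Conditions: Zn–Cu couple, Et2O/DME, rt, slow addition of 8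
Reagents that add atoms: none
Why: Dichloroketene, released by zinc dechlorination of the acid chloride, undergoes [2+2] cycloaddition with the terminal alkyne so that the unsubstituted alkyne carbon bonds to the ketene carbonyl carbon and the side chain lands on C3; DME ties up the ZnCl2 formed and so shields the dioxolane.

Step 6
Reactants: 10 4,4-dichloro-3-[(2-henicosyl-1,3-dioxolan-2-yl)methyl]cyclobut-2-en-1-one
Product: 11 3-[(2-henicosyl-1,3-dioxolan-2-yl)methyl]cyclobut-2-en-1-one
Conditions: Zn dust, TMEDA, AcOH, EtOH, 0 °C → rt
Reagents that add atoms: none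
Why: Zinc reductively dechlorinates the α,α-dichloroketone, and acetic acid buffered with TMEDA should remove both chlorines without reducing the strained enone and is too weak to open the dioxolane.

Step 7
Reactants: 11 3-[(2-henicosyl-1,3-dioxolan-2-yl)methyl]cyclobut-2-en-1-one; 12 ethoxyacetylene
Product: 17 3-ethoxy-5-[(2-henicosyl-1,3-dioxolan-2-yl)methyl]phenol, via vinylketene 13 (not isolated), via 4-alkenylcyclobutenone 14 (not isolated), via dienylketene 15 (not isolated), via cyclohexadienone 16 (not isolated)
Conditions: 12 (3 equiv, solution in hexanes), benzene, 80 °C, sealed tube, argon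
Reagents that add atoms: none
Why: In this Danheiser benzannulation, 11 should open at 80 °C by a conrotatory 4π electrocyclic reaction to vinylketene 13, whose ketene C=C adds to 12 in a [2+2] cycloaddition (bonds C1–C2 and C3–C4) to give 14; reversible 4π opening of 14 gives dienylketene 15, and disrotatory 6π electrocyclisation forms C1–C6 to give dienone 16, which tautomerises to phenol 17. The closest known reaction type is the thermal annulation of cyclobutenones with alkoxyacetylenes to resorcinol monoethers. The benzene ring is the only ring formed, closed by the 6π electrocyclisation of the isomer of 15 that has the alkenyl group cis to the ketene-bearing carbon; the other isomer returns to 14. No stereocentre survives, because the sp3 ring carbon of 14 forms as a racemate and is flattened on ring opening. The one selectivity needed is the orientation of the ketene–alkyne [2+2]: oxygen donation makes the unsubstituted alkyne carbon nucleophilic, so it bonds to the electrophilic ketene carbonyl carbon and the ethoxy-bearing carbon bonds to the ketene α-carbon, which sets OEt meta to OH and places the former C3 of 11 at arene C5. The medium contains no acid or base, so the ketal should persist, and the excess of alkyne limits acylation of the product phenol by 13.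

Step 8
Reactants: 17 3-ethoxy-5-[(2-henicosyl-1,3-dioxolan-2-yl)methyl]phenol
Product: 18 1-(3-ethoxy-5-hydroxyphenyl)tricosan-2-one
Conditions: 2 M HCl, THF, rt → 40 °C
Reagents that add atoms: water, O
Why: Acid-catalysed hydrolysis of the dioxolane should free the C2′ ketone, while the phenol, the aryl ethyl ether and the alkyl chain are inert to dilute aqueous acid.

Step 9
Reactants: 18 1-(3-ethoxy-5-hydroxyphenyl)tricosan-2-one
Product: 19 5-(2-oxotricosyl)resorcinol
Conditions: BBr3 (3.5 equiv), CH2Cl2, −78 °C → rt; H2O quench
Reagents that add atoms: none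
Why: In this BBr3 aryl ether cleavage, boron binds the ether oxygen, bromide removes the ethyl group and hydrolysis of the aryl borate on work-up should release the second phenol; the ketone and the saturated chain are untouched at low temperature.

Compound list
1 | 1-docosanol | CCCCCCCCCCCCCCCCCCCCCCO | starting material
2 | docosanal | CCCCCCCCCCCCCCCCCCCCCC=O | intermediate
3 | propargyl bromide (3-bromoprop-1-yne) | C#CCBr | starting material
4 | allenylzinc bromide (propa-1,2-dien-1-ylzinc bromide), not isolated | C=C=C[Zn]Br | intermediate
5 | pentacos-1-yn-4-ol (racemic) | CCCCCCCCCCCCCCCCCCCCCC(O)CC#C | intermediate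
6 | pentacos-1-yn-4-one | CCCCCCCCCCCCCCCCCCCCCC(=O)CC#C | intermediate
7 | 2-henicosyl-2-(prop-2-yn-1-yl)-1,3-dioxolane | CCCCCCCCCCCCCCCCCCCCCC1(CC#C)OCCO1 | intermediate
8 | trichloroacetyl chloride | O=C(Cl)C(Cl)(Cl)Cl | starting material
9 | dichloroketene, not isolated | O=C=C(Cl)Cl | intermediate
10 | 4,4-dichloro-3-[(2-henicosyl-1,3-dioxolan-2-yl)methyl]cyclobut-2-en-1-one | CCCCCCCCCCCCCCCCCCCCCC1(CC2=CC(=O)C2(Cl)Cl)OCCO1 | intermediate
11 | 3-[(2-henicosyl-1,3-dioxolan-2-yl)methyl]cyclobut-2-en-1-one | CCCCCCCCCCCCCCCCCCCCCC1(CC2=CC(=O)C2)OCCO1 | intermediate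
12 | ethoxyacetylene | CCOC#C | starting material
13 | vinylketene, 3-[(2-henicosyl-1,3-dioxolan-2-yl)methyl]buta-1,3-dien-1-one, not isolated | CCCCCCCCCCCCCCCCCCCCCC1(CC(=C)C=C=O)OCCO1 | intermediate
14 | 3-ethoxy-4-[3-(2-henicosyl-1,3-dioxolan-2-yl)prop-1-en-2-yl]cyclobut-2-en-1-one (racemic), not isolated | CCCCCCCCCCCCCCCCCCCCCC1(CC(=C)C2C(OCC)=CC2=O)OCCO1 | intermediate
15 | dienylketene, (3E)-3-ethoxy-5-[(2-henicosyl-1,3-dioxolan-2-yl)methyl]hexa-1,3,5-trien-1-one (alkenyl group cis to the ketene-bearing carbon), not isolated | CCCCCCCCCCCCCCCCCCCCCC1(CC(=C)/C=C(OCC)\C=C=O)OCCO1 | intermediate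
16 | 3-ethoxy-5-[(2-henicosyl-1,3-dioxolan-2-yl)methyl]cyclohexa-2,4-dien-1-one, not isolated | CCCCCCCCCCCCCCCCCCCCCC1(CC2=CC(OCC)=CC(=O)C2)OCCO1 | intermediate
17 | 3-ethoxy-5-[(2-henicosyl-1,3-dioxolan-2-yl)methyl]phenol | CCCCCCCCCCCCCCCCCCCCCC1(Cc2cc(O)cc(OCC)c2)OCCO1 | intermediate
18 | 1-(3-ethoxy-5-hydroxyphenyl)tricosan-2-one | CCCCCCCCCCCCCCCCCCCCCC(=O)Cc1cc(O)cc(OCC)c1 | intermediate
19 | 5-(2-oxotricosyl)resorcinol, 1-(3,5-dihydroxyphenyl)tricosan-2-one | CCCCCCCCCCCCCCCCCCCCCC(=O)Cc1cc(O)cc(O)c1 | target

Total step count: 9
Longest linear sequence: 9 steps (1 → 19); compounds 3, 8 and 12 are purchased.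

Steps most likely to fail

Step 7. The volatile alkyne may escape or fragment thermally before it intercepts the vinylketene, and the vinylketene may instead dimerise or acylate phenol already formed. The fallback gives up the ring construction and attaches the chain to a preformed resorcinol dimethyl ether by dithiane umpolung. It sets out from docosanal 2: 1,3-propanedithiol and BF3·OEt2 in CH2Cl2 should give 2-henicosyl-1,3-dithiane F1. Deprotonation with n-BuLi in THF at −30 °C gives 2-henicosyl-2-lithio-1,3-dithiane F2, which is alkylated with commercial 3,5-dimethoxybenzyl bromide to 2-(3,5-dimethoxybenzyl)-2-henicosyl-1,3-dithiane F3. Hydrolysis with MeI and CaCO3 in aqueous MeCN frees 1-(3,5-dimethoxyphenyl)tricosan-2-one F4, and BBr3 in CH2Cl2 removes both methyl ethers, so the fallback comes back to the route at 19.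

Step 4. The propargyl ketone may undergo prototropic shift to the allenyl ketone, during ketalisation or already in step 3, followed by conjugate addition of the glycol. The fallback installs the alkyne last, so that no β,γ-alkynyl ketone is ever present. It sets out from docosanal 2: Roskamp homologation with ethyl diazoacetate and catalytic SnCl2 in CH2Cl2 should give ethyl 3-oxotetracosanoate F5. Ethylene glycol and catalytic TsOH in toluene under Dean–Stark conditions give ethyl 2-(2-henicosyl-1,3-dioxolan-2-yl)acetate F6. Reduction with i-Bu2AlH at −78 °C gives 2-(2-henicosyl-1,3-dioxolan-2-yl)acetaldehyde F7, and Ohira–Bestmann homologation (dimethyl (1-diazo-2-oxopropyl)phosphonate, K2CO3, MeOH) converts the aldehyde into the terminal alkyne, so the fallback comes back to the route at 7.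

Step 5. ZnCl2 may open the dioxolane, the acid chloride may acylate the liberated oxygen, and chlorine may migrate within the dichlorocyclobutenone. The fallback replaces the dichloroketene by a keteniminium salt and so needs neither zinc nor a dechlorination. It sets out from alkyne 7: N,N-dimethylacetamide, Tf2O and 2,4,6-collidine in 1,2-dichloroethane generate N,N-dimethylketeniminium triflate F8. Its [2+2] cycloaddition with 7 at reflux should give 3-[(2-henicosyl-1,3-dioxolan-2-yl)methyl]-N,N-dimethylcyclobut-2-en-1-iminium triflate F9. Hydrolysis with aqueous NaHCO3 delivers the cyclobutenone directly, so the fallback comes back to the route at 11 and bypasses 10.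

Further compounds
F1 | step 7 | 2-henicosyl-1,3-dithiane | CCCCCCCCCCCCCCCCCCCCCC1SCCCS1
F2 | step 7 | 2-henicosyl-2-lithio-1,3-dithiane | CCCCCCCCCCCCCCCCCCCCCC1([Li])SCCCS1
F3 | step 7 | 2-(3,5-dimethoxybenzyl)-2-henicosyl-1,3-dithiane | CCCCCCCCCCCCCCCCCCCCCC1(Cc2cc(OC)cc(OC)c2)SCCCS1
F4 | step 7 | 1-(3,5-dimethoxyphenyl)tricosan-2-one | CCCCCCCCCCCCCCCCCCCCCC(=O)Cc1cc(OC)cc(OC)c1
F5 | step 4 | ethyl 3-oxotetracosanoate | CCCCCCCCCCCCCCCCCCCCCC(=O)CC(=O)OCC
F6 | step 4 | ethyl 2-(2-henicosyl-1,3-dioxolan-2-yl)acetate | CCCCCCCCCCCCCCCCCCCCCC1(CC(=O)OCC)OCCO1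
F7 | step 4 | 2-(2-henicosyl-1,3-dioxolan-2-yl)acetaldehyde | CCCCCCCCCCCCCCCCCCCCCC1(CC=O)OCCO1
F8 | step 5 | N,N-dimethylketeniminium triflate | C=C=[N+](C)C.[O-]S(=O)(=O)C(F)(F)F
F9 | step 5 | 3-[(2-henicosyl-1,3-dioxolan-2-yl)methyl]-N,N-dimethylcyclobut-2-en-1-iminium triflate | CCCCCCCCCCCCCCCCCCCCCC1(CC2=CC(=[N+](C)C)C2)OCCO1.[O-]S(=O)(=O)C(F)(F)F
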